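**Retrosynthetic overview**

The hexamer is cut two-directionally at its two outer CH2 bridges into a tetrameric butanoylphloroglucinol bis-Mannich base and two butanoylfilicinic acid enolates.
Each end ring is not made by methylating an arene but by skeletal isomerisation of the isomeric lactone 3-butanoyl-4-hydroxy-6-isopropyl-2-pyranone (a lactone-masked 2-acyl-3,5-dioxo acid), in which the isopropyl carbon is C-acylated by the lactone carbonyl.
Enabling feature: in each end ring (2-butanoyl-3,5-dihydroxy-4,4-dimethylcyclohexa-2,5-dienone) C4 is a C(CH3)2 carbon between the carbonyl-level carbons C3 and C5, so C3–C4 is an acyl carbon/isobutyryl α-carbon pair. C6–H, between C1 and C5, is the enolate carbon that takes the bridge, and the C2 symmetry lets both ends be made at once.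
Ring order: the four aromatic rings come from phloroglucinol and are linked first (dimer, then tetramer); the pyranone ring is made from a dioxinone; the two carbocyclic end rings are closed last, in the flask in which they are joined to the tetramer.

Key step: step 9

Remark on the chemistry: the target has no stereocentre. The end rings are drawn in the dienol tautomer of the given SMILES, and polyanionic intermediates are drawn as their neutral parents. Equivalents refer to the first reactant of a step unless stated.

**Step 1**
Reactants: 1 benzene-1,3,5-triol (phloroglucinol); 2 butanoyl chloride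
Product: 3 1-(2,4,6-trihydroxyphenyl)butan-1-one (butanoylphloroglucinol)
Conditions: AlCl3 (4 equiv), PhNO2, 25 → 60 °C; then ice/aq. HCl
Reagents that add atoms: none
Why: Friedel–Crafts acylation of a very electron-rich arene, in which the first acyl group deactivates the ring so that mono-C-acylation is expected.

**Step 2**
Reactants: 3 1-(2,4,6-trihydroxyphenyl)butan-1-one (two molecules, used in excess)
Product: 4 bis(3-butanoyl-2,4,6-trihydroxyphenyl)methane
Conditions: 1% aq. NaOH (1.0 equiv), 37% aq. CH2O (0.4 equiv), 0 °C; then 1 M HCl
Reagents that add atoms: formaldehyde, C=O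
Why: Base-mediated phenol–formaldehyde condensation (Lederer–Manasse hydroxymethylation followed by C-alkylation of a second ring), in which the limiting aldehyde and the excess of 3 should favour the methylene-bridged dimer over higher oligomers.

**Step 3**
Reactants: 4 bis(3-butanoyl-2,4,6-trihydroxyphenyl)methane
Product: 5 bis{3-butanoyl-5-[(dimethylamino)methyl]-2,4,6-trihydroxyphenyl}methane
Conditions: CH2(NMe2)2 (2.4 equiv), THF, 25 °C
Reagents that add atoms: N,N,N′,N′-tetramethylmethanediamine, CN(C)CN(C)C
Why: Phenol Mannich reaction with a preformed aminal, which should aminomethylate the single free CH of each ring and leave no nucleophilic aromatic carbon.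

**Step 4**
Reactants: 5 bis{3-butanoyl-5-[(dimethylamino)methyl]-2,4,6-trihydroxyphenyl}methane; 3 1-(2,4,6-trihydroxyphenyl)butan-1-one (10 equiv)
Product: 6 bis{3-butanoyl-5-[(3-butanoyl-2,4,6-trihydroxyphenyl)methyl]-2,4,6-trihydroxyphenyl}methane (linear tetramer with one free CH on each end ring)
Conditions: 1,4-dioxane, 90 °C, N2; excess 3 recovered
Reagents that add atoms: none
Why: Thermal Mannich-base exchange (loss of HNMe2 and C-alkylation of a free ring carbon of 3, an elimination–addition sequence), the usual way to methylene-bridged acylphloroglucinols, with the large excess of 3 expected to limit each terminus to one new ring.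

**Step 5**
Reactants: 6 linear tetramer
Product: 7 bis{3-butanoyl-5-[(3-butanoyl-5-[(dimethylamino)methyl]-2,4,6-trihydroxyphenyl)methyl]-2,4,6-trihydroxyphenyl}methane (tetramer bis-Mannich base)
Conditions: CH2(NMe2)2 (2.4 equiv), THF, 25 °C
Reagents that add atoms: N,N,N′,N′-tetramethylmethanediamine, CN(C)CN(C)C
Why: Phenol Mannich reaction as in step 3, at the only free aromatic CH of each end ring.

**Step 6**
Reactants: 8 2,2,6-trimethyl-4H-1,3-dioxin-4-one (2.0 equiv); 9 2-methylpropanoyl chloride (1.0 equiv)
Product: 10 2,2-dimethyl-6-(3-methyl-2-oxobutyl)-4H-1,3-dioxin-4-one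
Conditions: LiN(SiMe3)2 (2.0 equiv), THF, −78 °C; then 9, −78 → −20 °C; aq. NH4Cl
Reagents that add atoms: none
Why: γ-Acylation (vinylogous Claisen condensation) of the lithium dienolate of the dioxinone, a well-used entry to 6-(2-oxoalkyl)dioxinones, in which the second equivalent of dienolate takes up the acidic proton of the product.

**Step 7**
Reactants: 10 2,2-dimethyl-6-(3-methyl-2-oxobutyl)-4H-1,3-dioxin-4-one
Product: 12 4-hydroxy-6-(propan-2-yl)-2H-pyran-2-one, via acylketene 11 (not isolated)
Conditions: toluene, 110 °C
Reagents that add atoms: none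
Why: Thermal retro-hetero-Diels–Alder loss of acetone should give acylketene 11, which is acylated on the enol oxygen of its own 1,3-diketone to close the 4-hydroxy-2-pyranone, a standard pyranone synthesis.

**Step 8**
Reactants: 12 4-hydroxy-6-(propan-2-yl)-2H-pyran-2-one; 13 butanoic acid (1.1 equiv)
Product: 15 3-butanoyl-4-hydroxy-6-(propan-2-yl)-2H-pyran-2-one, via pyranonyl butanoate 14 (not isolated)
Conditions: DCC (1.2 equiv), DMAP (0.2 equiv), toluene, 25 → 90 °C
Reagents that add atoms: none
Why: Steglich esterification at O4 followed by the DMAP-mediated 1,3 O-to-C acyl shift (Fries-type) to C3, well known for 6-alkyl-4-hydroxy-2-pyranones and driven by the chelated β-tricarbonyl product.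

**Step 9**
Reactants: 15 3-butanoyl-4-hydroxy-6-(propan-2-yl)-2H-pyran-2-one (2.4 equiv per 7); 7 tetramer bis-Mannich base
Product: 18 target hexamer CNP0237140.0 (two butanoylfilicinic acid end rings and four butanoylphloroglucinol rings in a row; all joined by CH2 bridges), via dienylketene 16 (not isolated), via butanoylfilicinic acid 17 (not isolated)
Conditions: LiN(iPr)2 (3.3 equiv per 15), THF, −78 → 0 °C, then 50 °C; AcOH (3.3 equiv), 0 °C; then 7 (0.42 equiv per 15), 1,4-dioxane, 80 °C, N2; 1 M HCl work-up
Reagents that add atoms: none
Why: Proposed new method: LiN(iPr)2 should take 15 to its trianion (at O4, at the butanoyl α-carbon and at the isopropyl methine, as is known for 3-acyl-6-alkyl-4-hydroxy-2-pyranones), whose acyl-stabilised ester enolate expels the ring oxygen (E1cB) to give the dioxido-dienylketene 16, and the terminal C(CH3)2 carbon of 16 then adds to the ketene carbon, so that the lactone O1–C2 bond is exchanged for the C2–C(CH3)2 bond and the carbocycle 17 is obtained as its enolate. The closest known reaction types are the thermal 6π ring closure of dienylketenes to 6,6-disubstituted cyclohexa-2,4-dienones (the reverse of the Barton–Quinkert ring opening) and the base-induced Claisen-type conversion of 4-oxygenated 6-alkyl-2-pyranones into phloroglucinols. The one ring closed is the six-membered carbocycle of the end unit, in a 6-(enolendo)-exo-dig mode that can equally be read as a 6π electrocyclisation; the carbon formed is quaternary but carries two methyl groups, so no stereocentre arises here or anywhere in the target. The step needs C- over O-acylation and ring closure over loss of the butanoyl group: O-attack only gives back 15 and stays reversible whereas C-attack ends in the much more stable β-triketone enolate, the cis geometry of the diene is inherited from the pyranone ring, only the isopropyl carbon can reach the ketene carbon through a six-membered transition state, and no nucleophilic base is present that could cleave the acyl group. After buffering with AcOH, C6 of 17 (the only CH between two C–O carbons) is the nucleophile that takes up both aminomethyl termini of 7 by the known Mannich-base exchange, so that both end rings, both quaternary carbons and both outer bridges are set in one flask.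

**Compound list**

1 | benzene-1,3,5-triol (phloroglucinol) | Oc1cc(O)cc(O)c1 | starting material
2 | butanoyl chloride | CCCC(=O)Cl | starting material
3 | 1-(2,4,6-trihydroxyphenyl)butan-1-one | CCCC(=O)c1c(O)cc(O)cc1O | intermediate
4 | bis(3-butanoyl-2,4,6-trihydroxyphenyl)methane | CCCC(=O)c1c(O)cc(O)c(Cc2c(O)cc(O)c(C(=O)CCC)c2O)c1O | intermediate
5 | bis{3-butanoyl-5-[(dimethylamino)methyl]-2,4,6-trihydroxyphenyl}methane | CCCC(=O)c1c(O)c(CN(C)C)c(O)c(Cc2c(O)c(CN(C)C)c(O)c(C(=O)CCC)c2O)c1O | intermediate
6 | bis{3-butanoyl-5-[(3-butanoyl-2,4,6-trihydroxyphenyl)methyl]-2,4,6-trihydroxyphenyl}methane (linear tetramer) | CCCC(=O)c1c(O)cc(O)c(Cc2c(O)c(Cc3c(O)c(Cc4c(O)cc(O)c(C(=O)CCC)c4O)c(O)c(C(=O)CCC)c3O)c(O)c(C(=O)CCC)c2O)c1O | intermediate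
7 | bis{3-butanoyl-5-[(3-butanoyl-5-[(dimethylamino)methyl]-2,4,6-trihydroxyphenyl)methyl]-2,4,6-trihydroxyphenyl}methane (tetramer bis-Mannich base) | CCCC(=O)c1c(O)c(CN(C)C)c(O)c(Cc2c(O)c(Cc3c(O)c(Cc4c(O)c(CN(C)C)c(O)c(C(=O)CCC)c4O)c(O)c(C(=O)CCC)c3O)c(O)c(C(=O)CCC)c2O)c1O | intermediate
8 | 2,2,6-trimethyl-4H-1,3-dioxin-4-one | CC1=CC(=O)OC(C)(C)O1 | starting material
9 | 2-methylpropanoyl chloride | CC(C)C(Cl)=O | starting material
10 | 2,2-dimethyl-6-(3-methyl-2-oxobutyl)-4H-1,3-dioxin-4-one | CC(C)C(=O)CC1=CC(=O)OC(C)(C)O1 | intermediate
11 | 6-methyl-3,5-dioxohept-1-en-1-one (acylketene) | CC(C)C(=O)CC(=O)C=C=O | intermediate (not isolated)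
12 | 4-hydroxy-6-(propan-2-yl)-2H-pyran-2-one | CC(C)C1=CC(O)=CC(=O)O1 | intermediate
13 | butanoic acid | CCCC(O)=O | starting material
14 | 2-oxo-6-(propan-2-yl)-2H-pyran-4-yl butanoate | CCCC(=O)OC1=CC(=O)OC(C(C)C)=C1 | intermediate (not isolated)
15 | 3-butanoyl-4-hydroxy-6-(propan-2-yl)-2H-pyran-2-one | CCCC(=O)C1=C(O)C=C(C(C)C)OC1=O | intermediate
16 | (3E)-2-butanoyl-3,5-dihydroxy-6-methylhepta-1,3,5-trien-1-one (dienylketene; present as its lithium polyenolate) | O=C=C(C(=O)CCC)/C(O)=C\C(O)=C(C)C | intermediate (not isolated)
17 | 2-butanoyl-3,5-dihydroxy-4,4-dimethylcyclohexa-2,5-dien-1-one (butanoylfilicinic acid; present as its lithium enolate) | CCCC(=O)C1=C(O)C(C)(C)C(O)=CC1=O | intermediate (not isolated)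
18 | CNP0237140.0, the hexamer: two 2-butanoyl-3,5-dihydroxy-4,4-dimethyl-1-oxocyclohexa-2,5-dien-6-yl end rings and four 3-butanoyl-2,4,6-trihydroxyphenylene rings joined in a row by five CH2 bridges | CCCC(=O)C1=C(O)C(C)(C)C(O)=C(Cc2c(O)c(Cc3c(O)c(Cc4c(O)c(Cc5c(O)c(CC6=C(O)C(C)(C)C(O)=C(C(=O)CCC)C6=O)c(O)c(C(=O)CCC)c5O)c(O)c(C(=O)CCC)c4O)c(O)c(C(=O)CCC)c3O)c(O)c(C(=O)CCC)c2O)C1=O | target

**Step count and risks**

Total step count: 9. Longest linear sequence: 6 steps (steps 1, 2, 3, 4, 5 and 9, from phloroglucinol); the pyranone branch is steps 6, 7, 8 and 9.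

Steps most likely to fail:

Step 9 (proposed new method). The polyanion may fail to open to the ketene or may only close back to the lactone. The butanoyl group may be lost by retro-Claisen cleavage. In the second stage the methylene bridges may exchange by retro-Michael scrambling while amine is present. The fallback uses known chemistry and sets out from 3. Dearomatising geminal C-methylation of the acylphloroglucinol (NaOMe, MeI, MeOH, 0 → 25 °C) should give butanoylfilicinic acid, which is isolated and is compound 17 of the list. The route is rejoined at 17, which is heated with 7 as in the second stage of step 9. This fallback makes no compound outside the list (entry F0).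

Step 4. The growing chain may be alkylated again by further Mannich base (oligomer formation), and the bridges may exchange at 90 °C. The fallback changes the order of unions to 2 + 2 + 2, so that no free tetramer is needed. It sets out from 17 (isolated after the first stage of step 9, or from the fallback above). Aminomethylation with CH2(NMe2)2 (THF, 25 °C) should give 2-butanoyl-6-[(dimethylamino)methyl]-3,5-dihydroxy-4,4-dimethylcyclohexa-2,5-dien-1-one F1. Heating F1 with an excess of 3 (dioxane, 90 °C) should give 2-butanoyl-6-[(3-butanoyl-2,4,6-trihydroxyphenyl)methyl]-3,5-dihydroxy-4,4-dimethylcyclohexa-2,5-dien-1-one F2. Its only free aromatic CH is then joined, two equivalents at once, to the dimer bis-Mannich base 5 (dioxane, 80 °C), which comes back to the route at 18; compounds 6 and 7 are then not made.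

Step 6. O-acylation and double acylation of the dienolate may compete, and the dienolate may be quenched by the more acidic product. The fallback sets out from 8. Aldol addition of its lithium dienolate (LiN(iPr)2, THF, −78 °C) to 2-methylpropanal should give racemic 6-(2-hydroxy-3-methylbutyl)-2,2-dimethyl-4H-1,3-dioxin-4-one F3. Oxidation of the secondary alcohol (Dess–Martin periodinane, CH2Cl2, 25 °C) removes the stereocentre and comes back to the route at 10.

**Further compounds**

F0 | step 9 | none | none
F1 | step 4 | 2-butanoyl-6-[(dimethylamino)methyl]-3,5-dihydroxy-4,4-dimethylcyclohexa-2,5-dien-1-one | CCCC(=O)C1=C(O)C(C)(C)C(O)=C(CN(C)C)C1=O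
F2 | step 4 | 2-butanoyl-6-[(3-butanoyl-2,4,6-trihydroxyphenyl)methyl]-3,5-dihydroxy-4,4-dimethylcyclohexa-2,5-dien-1-one | CCCC(=O)C1=C(O)C(C)(C)C(O)=C(Cc2c(O)cc(O)c(C(=O)CCC)c2O)C1=O
F3 | step 6 | 6-(2-hydroxy-3-methylbutyl)-2,2-dimethyl-4H-1,3-dioxin-4-one (racemic) | CC(C)C(O)CC1=CC(=O)OC(C)(C)O1
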